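Assumption: the chain of 17 is numbered from the aryl-bearing carbon (C1) to the terminal methyl (C14). The (S)-configured Cl,MeO-BIPHEP ligand is taken as the one that leads to the (S,S)-diol 6; if the sense of induction should be the opposite, the mirror-image ligand is used with no other change.

## Structural features

The target is an open-chain compound: a saturated fourteen-carbon chain whose C1 is bonded to ring A, a 4-hydroxy-3-methoxyphenyl ring, and which carries secondary hydroxyls at C3 and C5; there is no other ring. The two stereocentres, C3 and C5, are not adjacent: the C4 methylene lies between them, both are S, and they stand in a 1,3-anti relationship. Seen from C4 the two flanks differ only at a distance (an arylethyl arm on C3, a nonyl arm on C5), so the C2–C6 core is C2-symmetric in all but its ends. The fragile groups are the free, electron-rich phenol, which is acidic toward organometallics and easily oxidised, and the 1,3-diol, whose O5 can close a tetrahydropyran onto any cation generated at the benzylic C1. The real difficulty is to fix the absolute configuration of two isolated carbinol centres and their anti relationship in a chain with no neighbouring group to relay stereochemistry, and then to tell two nearly equivalent ends apart. The key step uses the fact that C3–C4–C5 with oxygen on C3 and C5 is the skeleton of propane-1,3-diol and that C2 and C6 are plain methylenes: each can arrive as the CH2 of an allyl group, so both C–C bonds and both stereocentres can be made at once on a C2-symmetric (S,S)-diene diol.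

## Logic of the disconnections

17 is traced back to 16 by tying O3 and O5 into an isopropylidene ketal. No skeletal bond is cut. The ketal masks the diol through the organometallic, metathesis and reductive steps, and it keeps both oxygens from attacking a benzylic cation at C1. The gain is a last step that is a plain hydrolysis. The demand is that the ketal be removed only after C1 has become a methylene, under acid that leaves the phenol alone.

16 is traced back to 15 by three functional-group additions: a C7=C8 double bond, a hydroxyl on C1 and a benzyl group on the phenol oxygen. Each is the trace of the bond-forming step that precedes it, and one reductive operation removes all three. The demand is that hydrogenolysis of the benzylic C1–O bond go to completion while the ketal stays in place.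

15 is cut at C7=C8 into 13 and 14. C8–C14 is a commodity terminal alkene, and C6–C7 is already present in 13 as an allyl arm. The tail is added in one step with no change of oxidation level. The forward step must favour the cross product over the homodimers, which an excess of 14 secures; the alkene geometry does not matter.

13 is cut at the C1–aryl bond into aldehyde 9 and the organomagnesium 12. C1 is the one carbon at which an aryl nucleophile can deliver ring A directly, and the configuration of the new C1 carbinol is irrelevant. A free phenol would destroy 12 as it forms, so 12 is drawn from the benzyl ether 11, and 11 from 10 by cutting the O–CH2Ph bond. The forward addition must be run cold so that the β-alkoxy aldehyde neither enolises nor eliminates.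

9 is traced back to 7 by giving C1 back the methylene carbon it has lost (C1=O becomes C1=CH2). This restores a second allyl arm and with it the C2 axis, so the precursor has two identical ends. The price is one discarded carbon. The forward step must cleave one of two homotopic vinyl groups and not both: either gives the same product, but conversion has to be held back and unreacted 7 recycled.

7 is traced back to 6 by removing the ketal; no skeletal bond is cut, and the forward step only has to close a six-membered ketal on an anti 1,3-diol.

6 is cut at the two bonds that become C2–C3 and C5–C6 of 17 (C3–C4 and C6–C7 of 6). Both stereocentres vanish, and what remains is 1 and two molecules of 2. The forward step must oxidise each terminus of 1 in the flask, control the face of each transient aldehyde (3 and 5), and override the influence of the first carbinol during the second addition.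

## Other disconnections considered

Alternative 1: The cut is made in the oxygen pattern and not in the skeleton. The C4 methylene is traced back to an epoxide carbon, so the whole chain comes from racemic (E)-1-(4-benzyloxy-3-methoxyphenyl)tetradec-3-en-5-ol A1. In the forward key step Ti(OiPr)4 (tetravalent titanium), L-(+)-diisopropyl tartrate and t-BuOOH would epoxidise the (5S)-enantiomer of A1 faster than its mirror image and give the erythro epoxy alcohol (3S,4S,5S)-1-(4-benzyloxy-3-methoxyphenyl)-3,4-epoxytetradecan-5-ol A2, forming C3–O and C4–O and closing one oxirane. Hydroxyl-directed hydride delivery to C4 with NaAlH2(OCH2CH2OMe)2 and hydrogenolysis of the benzyl group would then complete 17.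
- In its favour: one well-understood reagent sets the absolute configuration and the erythro relationship; the two ends are different from the start; the metal is cheap.
- Against it here: at most half of A1 can be used; the enantiopurity of A2 depends on where the conversion is stopped; hydride attack at C3 instead of C4 is a known leak for secondary epoxy alcohols; A1 must first be built by several C–C bond-forming steps.
- Comparison: in stereochemical predictability the titanium–tartrate template is the equal of the iridium catalyst. In needing no statistical desymmetrisation it is the better plan. In step count the two are about equal. The chosen plan is ahead in that its key step makes two skeletal bonds where this one makes none, and its unreacted 7 can be recycled whereas the slow enantiomer of A1 is lost.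

Alternative 2: C1–C2 is cut together with a temporary C1–O5 bond, which leads to (S)-tridec-1-en-4-ol A3 and 4-formyl-2-methoxyphenyl acetate (vanillin acetate) A4. Under CF3CO2H these would condense to an oxocarbenium ion that cyclises through a chair with equatorial substituents (6-endo attack of the alkene) and is captured at C3 by trifluoroacetate. The product is all-cis (6S)-2-(4-acetoxy-3-methoxyphenyl)-6-nonyltetrahydropyran-4-yl trifluoroacetate A5. Hydrogenolysis of the benzylic ring C–O bond and solvolysis of the two esters would give 17.
- In its favour: it is the shortest plan; the C5 centre relays its configuration to C3 through the chair, so only one asymmetric step is needed; the arene is joined in the same step that installs O3; no carbon is discarded.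
- Against it here: an electron-rich aryl aldehyde stabilises the benzylic oxocarbenium ion, so a reversible 2-oxonia-Cope rearrangement can erode the enantiopurity carried by A3 and exchange side chains; the ring is made only to be destroyed; the trifluoroacetate is labile.
- Comparison: both plans end with palladium-mediated hydrogenolysis of a benzylic C1–O bond, and on that point they are equal. Alternative 2 is clearly better in step count (about four steps against eight) and in atom economy on the arene side. The chosen plan is more secure in stereochemistry: both centres are set by the catalyst and a mis-set centre is drained into a separable meso compound, whereas here the enantiopurity of A3 can only be lost.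

Alternative 3: C1–C2 and C6–C7 are cut, which leaves C2–C6 as (2R,4R)-1,2:4,5-diepoxypentane A6. The descriptor is R,R although no bond at the stereocentres changes, because the CIP priorities change on opening. In one flask, CuI (monovalent copper) would catalyse opening of one oxirane by octylmagnesium bromide A7 and then of the other by [4-(benzyloxy)-3-methoxyphenyl]methylmagnesium chloride A8. This gives (3S,5S)-1-(4-benzyloxy-3-methoxyphenyl)tetradecane-3,5-diol A9; no ring closes and two oxiranes open. Debenzylation of A9 gives 17.
- In its favour: it rests on the same insight as the chosen plan, the C2-symmetric C3–C5 core, but both ends arrive complete; the diol needs no protection; there is no redox adjustment and no lost carbon.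
- Against it here: the first opening is statistical, and the mixture goes straight into the second addition, so A9 must be separated from two symmetrical diols of similar polarity; an electron-rich benzylic Grignard reagent such as A8 is prone to Wurtz coupling while it is made; A6 needs its own enantioselective preparation and is a volatile bis-alkylating agent.
- Comparison: in recognising the symmetry, and in having to desymmetrise two homotopic ends statistically, the two plans are equal. Alternative 3 is better in convergence and in the number of steps after the key step (one against seven). The chosen plan is ahead in that the chirality is created catalytically from two commodity chemicals, its statistical step leaves recyclable starting material, and it avoids a hazardous diepoxide.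

Key step: step 1

## Route

Step 1
Reactants: 1 propane-1,3-diol; 2 allyl acetate (two molecules react with each molecule of 1)
Product: 6 (4S,6S)-nona-1,8-diene-4,6-diol, via 3-hydroxypropanal 3 (not isolated), via (3S)-hex-5-ene-1,3-diol 4 (not isolated), via (3S)-3-hydroxyhex-5-enal 5 (not isolated)
Conditions: [Ir(cod)Cl]2 (5 mol%), (S)-Cl,MeO-BIPHEP (10 mol%), 4-chloro-3-nitrobenzoic acid (20 mol%), Cs2CO3 (40 mol%), 2 (10 equiv), 1,4-dioxane, 90 °C, sealed vessel
Reagents that add atoms: none
Why: In the flask [Ir(cod)Cl]2, the bisphosphine, the nitrobenzoate and 2 assemble into a cyclometalated C,O-benzoate π-allyl complex of trivalent iridium; exchange with 1 gives an iridium alkoxide that undergoes β-hydride elimination to aldehyde 3. The iridium hydride is deprotonated by carbonate to monovalent iridium, which adds 2 oxidatively and regenerates the π-allyl complex, so the alcohol itself is the reductant and no allyl-metal reagent is needed. The σ-allyl form adds to the bound aldehyde through a closed six-membered chair transition state and gives 4 after alkoxide exchange; the same cycle at the other CH2OH terminus passes through 5 and ends at 6, forming C3–C4 and C6–C7 of 6 (C2–C3 and C5–C6 of 17). The closest known reaction type is the iridium-catalysed transfer-hydrogenative carbonyl allylation from the alcohol oxidation level, in its two-directional form on 1,3-diols. No ring is closed. Both new stereocentres (C4 and C6 of 6) are set by the chiral bisphosphine on the octahedral iridium centre, which fixes the aldehyde face presented to the allyl ligand; in the second addition this catalyst control overrides 1,3-induction from the existing carbinol, so the same sense is imposed twice and the anti, C2-symmetric diol results. The step needs enantiofacial selectivity at two transient aldehydes and chemoselectivity for the primary termini, which is secured because only primary carbinols are dehydrogenated at a useful rate and the catalyst does not allylate ketones. A wrongly set first centre is carried mainly into the meso diastereomer, which is removed by chromatography, so the enantiopurity of 6 should exceed that of a single addition.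

Step 2
Reactants: 6 (4S,6S)-nona-1,8-diene-4,6-diol
Product: 7 (4S,6S)-2,2-dimethyl-4,6-di(prop-2-en-1-yl)-1,3-dioxane
Conditions: 2,2-dimethoxypropane, PPTS (cat.), CH2Cl2, rt
Reagents that add atoms: 2,2-dimethoxypropane, COC(C)(C)OC
Why: Acid-catalysed transketalisation of the 1,3-diol; the anti diol closes readily to the 1,3-dioxane (as a twist-boat) with methanol as the only by-product and no stereocentre involved, and the ketal shields both hydroxyls from ozone, from the Grignard reagent and later from a benzylic cation at C1.

Step 3
Reactants: 7 (4S,6S)-2,2-dimethyl-4,6-di(prop-2-en-1-yl)-1,3-dioxane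
Product: 9 2-[(4R,6S)-2,2-dimethyl-6-(prop-2-en-1-yl)-1,3-dioxan-4-yl]acetaldehyde, via mono-ozonide 8 (not isolated)
Conditions: O3 (0.65 equiv, titrated solution in CH2Cl2), CH2Cl2, −78 °C; then PPh3, −78 °C → rt; unreacted 7 recovered and recycled
Reagents that add atoms: ozone, [O-][O+]=O
Why: Ozonolysis with reductive work-up (cycloaddition, cycloreversion and recombination to ozonide 8, which PPh3 reduces to 9 and formaldehyde); the two vinyl groups are interchanged by the C2 axis, so either gives the same 9, and with ozone limiting the binomial distribution for two independent arms predicts mainly 9 and recoverable 7 with roughly a tenth of dialdehyde. No stereocentre is touched; the ring carbon next to the new CH2CHO changes descriptor from S to R only because the CIP priorities change.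

Step 4
Reactants: 10 4-bromo-2-methoxyphenol
Product: 11 1-(benzyloxy)-4-bromo-2-methoxybenzene
Conditions: BnBr, K2CO3, DMF, 60 °C
Reagents that add atoms: benzyl bromide, BrCc1ccccc1
Why: Williamson ether synthesis on the phenoxide; the benzyl group removes the acidic proton that would destroy the Grignard reagent and is lost later in the hydrogenation of step 7 at no extra cost.

Step 5
Reactants: 9 2-[(4R,6S)-2,2-dimethyl-6-(prop-2-en-1-yl)-1,3-dioxan-4-yl]acetaldehyde; 11 1-(benzyloxy)-4-bromo-2-methoxybenzene
Product: 13 (1RS)-1-[4-(benzyloxy)-3-methoxyphenyl]-2-[(4S,6S)-2,2-dimethyl-6-(prop-2-en-1-yl)-1,3-dioxan-4-yl]ethan-1-ol, via arylmagnesium bromide 12 (not isolated)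
Conditions: 11, Mg turnings, I2 (cat.), THF, 50 °C; then 9, THF, −78 → 0 °C; H2O quench
Reagents that add atoms: none
Why: Magnesium insertion into the aryl bromide gives 12, whose Grignard 1,2-addition to the unhindered aldehyde at low temperature (which suppresses enolisation and β-alkoxide elimination) forms the C1–aryl bond; the new C1 carbinol forms as both epimers, which does not matter because C1 becomes a methylene in step 7.

Step 6
Reactants: 13 (1RS)-1-[4-(benzyloxy)-3-methoxyphenyl]-2-[(4S,6S)-2,2-dimethyl-6-(prop-2-en-1-yl)-1,3-dioxan-4-yl]ethan-1-ol; 14 oct-1-ene
Product: 15 (1RS)-1-[4-(benzyloxy)-3-methoxyphenyl]-2-[(4S,6S)-2,2-dimethyl-6-(non-2-en-1-yl)-1,3-dioxan-4-yl]ethan-1-ol (E/Z mixture)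
Conditions: 14 (5 equiv), second-generation Grubbs catalyst RuCl2(=CHPh)(PCy3)(H2IMes) (5 mol%), CH2Cl2, 40 °C
Reagents that add atoms: none
Why: Olefin cross-metathesis between two unhindered terminal alkenes through ruthenium alkylidene and metallacyclobutane intermediates, driven by loss of ethene; the excess of 14 pushes the distribution toward the cross product, its homodimer is a non-polar hydrocarbon that is easily removed, and the alkene geometry is irrelevant because the alkene is hydrogenated next.

Step 7
Reactants: 15 (1RS)-1-[4-(benzyloxy)-3-methoxyphenyl]-2-[(4S,6S)-2,2-dimethyl-6-(non-2-en-1-yl)-1,3-dioxan-4-yl]ethan-1-ol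
Product: 16 4-{2-[(4S,6S)-2,2-dimethyl-6-nonyl-1,3-dioxan-4-yl]ethyl}-2-methoxyphenol
Conditions: H2 (4 bar), 10% Pd/C, EtOAc–AcOH (20:1), rt
Reagents that add atoms: none
Why: Heterogeneous hydrogenation saturates C7=C8 and cleaves the O-benzyl ether; the freed para-hydroxyl then activates the benzylic C1–O bond, which is hydrogenolysed to CH2 with mild acid assistance, while the ketal keeps O3 and O5 from trapping a benzylic cation and should survive the weakly acidic, nearly anhydrous medium. C3 and C5 are not benzylic and stay untouched.

Step 8
Reactants: 16 4-{2-[(4S,6S)-2,2-dimethyl-6-nonyl-1,3-dioxan-4-yl]ethyl}-2-methoxyphenol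
Product: 17 (3S,5S)-1-(4-hydroxy-3-methoxyphenyl)tetradecane-3,5-diol
Conditions: 1 M aq. HCl–THF (1:4), rt
Reagents that add atoms: none
Why: Acid-catalysed hydrolysis of the isopropylidene ketal, run only after C1 has become a methylene so that no benzylic cation can be captured by O5; the C–O bonds at C3 and C5 are not broken, so the (3S,5S) configuration set in step 1 is delivered unchanged.

## Compound list

1 | propane-1,3-diol | OCCCO | starting material
2 | allyl acetate (prop-2-en-1-yl acetate) | CC(=O)OCC=C | starting material
3 | 3-hydroxypropanal | OCCC=O | intermediate
4 | (3S)-hex-5-ene-1,3-diol | OCC[C@@H](O)CC=C | intermediate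
5 | (3S)-3-hydroxyhex-5-enal | O=CC[C@@H](O)CC=C | intermediate
6 | (4S,6S)-nona-1,8-diene-4,6-diol | C=CC[C@H](O)C[C@@H](O)CC=C | intermediate
7 | (4S,6S)-2,2-dimethyl-4,6-di(prop-2-en-1-yl)-1,3-dioxane | C=CC[C@H]1C[C@H](CC=C)OC(C)(C)O1 | intermediate
8 | mono-ozonide of 7: 3-{[(4R,6S)-2,2-dimethyl-6-(prop-2-en-1-yl)-1,3-dioxan-4-yl]methyl}-1,2,4-trioxolane (both epimers at the trioxolane carbon) | C=CC[C@H]1C[C@H](CC2OCOO2)OC(C)(C)O1 | intermediate
9 | 2-[(4R,6S)-2,2-dimethyl-6-(prop-2-en-1-yl)-1,3-dioxan-4-yl]acetaldehyde | C=CC[C@H]1C[C@H](CC=O)OC(C)(C)O1 | intermediate
10 | 4-bromo-2-methoxyphenol | COc1cc(Br)ccc1O | starting material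
11 | 1-(benzyloxy)-4-bromo-2-methoxybenzene | COc1cc(Br)ccc1OCc1ccccc1 | intermediate
12 | [4-(benzyloxy)-3-methoxyphenyl]magnesium bromide | COc1cc([Mg]Br)ccc1OCc1ccccc1 | intermediate
13 | (1RS)-1-[4-(benzyloxy)-3-methoxyphenyl]-2-[(4S,6S)-2,2-dimethyl-6-(prop-2-en-1-yl)-1,3-dioxan-4-yl]ethan-1-ol | C=CC[C@H]1C[C@H](CC(O)c2ccc(OCc3ccccc3)c(OC)c2)OC(C)(C)O1 | intermediate
14 | oct-1-ene | C=CCCCCCC | starting material
15 | (1RS)-1-[4-(benzyloxy)-3-methoxyphenyl]-2-[(4S,6S)-2,2-dimethyl-6-(non-2-en-1-yl)-1,3-dioxan-4-yl]ethan-1-ol (E/Z mixture) | CCCCCCC=CC[C@H]1C[C@H](CC(O)c2ccc(OCc3ccccc3)c(OC)c2)OC(C)(C)O1 | intermediate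
16 | 4-{2-[(4S,6S)-2,2-dimethyl-6-nonyl-1,3-dioxan-4-yl]ethyl}-2-methoxyphenol | CCCCCCCCC[C@H]1C[C@H](CCc2ccc(O)c(OC)c2)OC(C)(C)O1 | intermediate
17 | (3S,5S)-1-(4-hydroxy-3-methoxyphenyl)tetradecane-3,5-diol | CCCCCCCCC[C@H](O)C[C@@H](O)CCc1ccc(O)c(OC)c1 | target

## Step count and least certain steps

Total step count: 8.
Longest linear sequence: 7 steps (steps 1, 2, 3, 5, 6, 7 and 8, from 1 to 17); step 4 is a one-step side branch.

**Step 1 (key step).** The most likely failure is stalling after the first allylation: the catalyst has to survive a long reaction at 90 °C, and if it dies early the mono-adduct accumulates. A second risk is partial substrate control in the second addition, which would raise the share of the meso diastereomer. The sense of induction also has to be confirmed on 6.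

The fallback sets out from 1 and comes back at 6, using stepwise classical chemistry:
- Mono-etherification of 1 (NaH, 4-methoxybenzyl chloride, THF) gives 3-[(4-methoxybenzyl)oxy]propan-1-ol F1.
- Parikh–Doering oxidation gives 3-[(4-methoxybenzyl)oxy]propanal F2.
- Brown allylation with the B-allyldiisopinocampheylborane made from (−)-Ipc2BOMe and allylmagnesium bromide should give (3S)-1-[(4-methoxybenzyl)oxy]hex-5-en-3-ol F3.
- Anhydrous DDQ oxidation closes the cyclic acetal (4S)-2-(4-methoxyphenyl)-4-(prop-2-en-1-yl)-1,3-dioxane F4.
- i-Bu2AlH opens it at the less hindered oxygen to (3S)-3-[(4-methoxybenzyl)oxy]hex-5-en-1-ol F5.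
- Dess–Martin oxidation gives (3S)-3-[(4-methoxybenzyl)oxy]hex-5-enal F6.
- Chelation-controlled Hosomi–Sakurai allylation (TiCl4, allyltrimethylsilane, CH2Cl2, −78 °C), in which the six-membered titanium chelate directs attack anti to the C3 substituent, gives (4S,6S)-6-[(4-methoxybenzyl)oxy]nona-1,8-dien-4-ol F7.
- DDQ in wet CH2Cl2 then returns to 6.

**Step 3.** The most likely failure is over-cleavage of the second vinyl group, because the two arms react independently and at the same rate, together with evaporative loss of the fairly volatile 7 and 9 during work-up. The fallback sets out from 7 and comes back at 9 in two steps. Upjohn dihydroxylation with the co-oxidant limiting (OsO4 cat., N-methylmorpholine N-oxide 0.6 equiv, acetone–water) gives 3-[(4S,6S)-2,2-dimethyl-6-(prop-2-en-1-yl)-1,3-dioxan-4-yl]propane-1,2-diol F8 as both epimers at the new carbinol. F8 differs enough in polarity from 7 and from the tetraol for a silica plug to separate them, and 7 is recycled. NaIO4 in THF–water then cleaves F8 to 9.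

**Step 7.** The most likely failure is incomplete hydrogenolysis of the benzylic C1–O bond, so that the reaction stops at the debenzylated benzylic alcohol. If stronger acid is then used, the ketal can be lost and O5 can cyclise onto the benzylic cation. The fallback sets out from 15 and comes back at 16 in three steps:
- Xanthate formation (NaH, CS2, then MeI, THF) gives the benzylic S-methyl xanthate F9.
- Barton–McCombie reduction ((Me3Si)3SiH, AIBN, toluene, 80 °C) removes the C1 oxygen by a radical chain that needs neither acid nor palladium and gives (4S,6S)-4-{2-[4-(benzyloxy)-3-methoxyphenyl]ethyl}-2,2-dimethyl-6-(non-2-en-1-yl)-1,3-dioxane F10.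
- Neutral hydrogenation (H2, Pd/C, EtOAc) then only has to saturate the alkene and cleave the benzyl ether, and gives 16.

**Step 6.** The most likely failure is self-metathesis of 14 outrunning the cross reaction and consuming the catalyst, or ruthenium hydride-induced double-bond migration before metathesis, which would shorten the chain by one carbon. The fallback sets out from 13 and comes back at 15 in two steps. Lemieux–Johnson cleavage of the remaining vinyl group (OsO4 cat., NaIO4, 2,6-lutidine, dioxane–water) gives 2-[(4R,6S)-6-{(2RS)-2-[4-(benzyloxy)-3-methoxyphenyl]-2-hydroxyethyl}-2,2-dimethyl-1,3-dioxan-4-yl]acetaldehyde F11. Wittig olefination with the ylide from heptyltriphenylphosphonium bromide and NaN(SiMe3)2 (3 equiv, THF, −78 °C → rt; one equivalent is taken up by the free hydroxyl) gives 15, mainly as the Z isomer, which is acceptable because the alkene is hydrogenated in step 7.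

## Further compounds

F1 | step 1 | 3-[(4-methoxybenzyl)oxy]propan-1-ol | COc1ccc(COCCCO)cc1
F2 | step 1 | 3-[(4-methoxybenzyl)oxy]propanal | COc1ccc(COCCC=O)cc1
F3 | step 1 | (3S)-1-[(4-methoxybenzyl)oxy]hex-5-en-3-ol | COc1ccc(COCC[C@@H](O)CC=C)cc1
F4 | step 1 | (4S)-2-(4-methoxyphenyl)-4-(prop-2-en-1-yl)-1,3-dioxane (acetal carbon not specified) | C=CC[C@H]1CCOC(c2ccc(OC)cc2)O1
F5 | step 1 | (3S)-3-[(4-methoxybenzyl)oxy]hex-5-en-1-ol | OCC[C@@H](OCc1ccc(OC)cc1)CC=C
F6 | step 1 | (3S)-3-[(4-methoxybenzyl)oxy]hex-5-enal | O=CC[C@@H](OCc1ccc(OC)cc1)CC=C
F7 | step 1 | (4S,6S)-6-[(4-methoxybenzyl)oxy]nona-1,8-dien-4-ol | C=CC[C@H](O)C[C@@H](OCc1ccc(OC)cc1)CC=C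
F8 | step 3 | 3-[(4S,6S)-2,2-dimethyl-6-(prop-2-en-1-yl)-1,3-dioxan-4-yl]propane-1,2-diol (both epimers at the new carbinol) | C=CC[C@H]1C[C@H](CC(O)CO)OC(C)(C)O1
F9 | step 7 | benzylic S-methyl xanthate (O-alkyl S-methyl carbonodithioate at the C1 oxygen of 15; E/Z and C1-epimer mixture) | CCCCCCC=CC[C@H]1C[C@H](CC(OC(=S)SC)c2ccc(OCc3ccccc3)c(OC)c2)OC(C)(C)O1
F10 | step 7 | (4S,6S)-4-{2-[4-(benzyloxy)-3-methoxyphenyl]ethyl}-2,2-dimethyl-6-(non-2-en-1-yl)-1,3-dioxane (E/Z mixture) | CCCCCCC=CC[C@H]1C[C@H](CCc2ccc(OCc3ccccc3)c(OC)c2)OC(C)(C)O1
F11 | step 6 | 2-[(4R,6S)-6-{(2RS)-2-[4-(benzyloxy)-3-methoxyphenyl]-2-hydroxyethyl}-2,2-dimethyl-1,3-dioxan-4-yl]acetaldehyde | O=CC[C@H]1C[C@H](CC(O)c2ccc(OCc3ccccc3)c(OC)c2)OC(C)(C)O1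
A1 | alternative 1 | (E)-1-(4-benzyloxy-3-methoxyphenyl)tetradec-3-en-5-ol (racemic) | CCCCCCCCCC(O)/C=C/CCc1ccc(OCc2ccccc2)c(OC)c1
A2 | alternative 1 | (3S,4S,5S)-1-(4-benzyloxy-3-methoxyphenyl)-3,4-epoxytetradecan-5-ol | CCCCCCCCC[C@H](O)[C@@H]1O[C@H]1CCc1ccc(OCc2ccccc2)c(OC)c1
A3 | alternative 2 | (S)-tridec-1-en-4-ol | CCCCCCCCC[C@H](O)CC=C
A4 | alternative 2 | 4-formyl-2-methoxyphenyl acetate (vanillin acetate) | COc1cc(C=O)ccc1OC(C)=O
A5 | alternative 2 | all-cis (6S)-2-(4-acetoxy-3-methoxyphenyl)-6-nonyltetrahydropyran-4-yl trifluoroacetate | CCCCCCCCC[C@H]1C[C@@H](OC(=O)C(F)(F)F)C[C@@H](c2ccc(OC(C)=O)c(OC)c2)O1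
A6 | alternative 3 | (2R,4R)-1,2:4,5-diepoxypentane | C1[C@H](O1)C[C@H]1OC1
A7 | alternative 3 | octylmagnesium bromide | CCCCCCCC[Mg]Br
A8 | alternative 3 | [4-(benzyloxy)-3-methoxyphenyl]methylmagnesium chloride | COc1cc(C[Mg]Cl)ccc1OCc1ccccc1
A9 | alternative 3 | (3S,5S)-1-(4-benzyloxy-3-methoxyphenyl)tetradecane-3,5-diol | CCCCCCCCC[C@H](O)C[C@@H](O)CCc1ccc(OCc2ccccc2)c(OC)c1
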